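The coupling partner is the charge to follow through this flask.

    starting material + coupling partner → mono adduct + by-product (k1 = 7.0 M⁻¹ s⁻¹)
    coupling partner + mono adduct → bis adduct + by-product (k2 = 6.0 M⁻¹ s⁻¹)
    coupling partner + bis adduct → triple product + by-product (k3 = 1.3 M⁻¹ s⁻¹)
    coupling partner + triple product → tetra adduct + by-product (k4 = 1.7 M⁻¹ s⁻¹)
    bis adduct + by-product → side product (k5 = 11 M⁻¹ s⁻¹)
    bis adduct ⇌ isomer of the product (K6 = 12, k6 = 0.037 s⁻¹)
starting material 20 mM; coupling partner 1.50 equiv; time 50 min
1. why nothing more happens at 50 min, or that something still does (forward and back rates have come level / it is still moving / the coupling partner has run out first / all of the starting material has reacted)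
2. share of the starting material used up at 50 min
3. side product at 50 min, in percent of the starting material charged
- the reaction counts as stopped when no species that holds the starting material changes by six tenths of a point or more over the second half of the time
- run time (flask): 50 min

First ask where a bis adduct goes. Divide its two losses so that time drops out: at equal c(by-product) and c(coupling partner), the step to side product runs 8.46 times as fast as the step to triple product. Count it as side product, then. Each side product costs 2 coupling partners, so the charge allows 75.0 %, less than the whole starting material, and the coupling partner is the limiting reagent.

Next ask where the partner stops. Divide the rate of mono adduct use by that of starting material use: time and c(coupling partner) both drop out. What remains is c(mono adduct) over c(starting material), times the selectivity factor, the second rate constant over the first, s = 0.857. With x the fraction of starting material left, the mono adduct fraction m is x raised to s, less x, over the gap between one and s. Counting no step past the bis adduct, partner used is twice the conversion, less m.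

Try x = 11.1 %. Then m = 28.7 % and the demand is 1.49 per starting material, which meets the 1.50 equiv charged. My reckoning is therefore 88.9 % conversion and 60.2 % past the mono adduct, which is my estimate for side product. With c(coupling partner) at 20 mM, the half-life of starting material would be about 0.0825 min, far shorter than 50 min.

The forecast says: the coupling partner has run out first, conversion 88.5 %, side product 58 %, on the ground that “By-product stays in excess over the bis adduct”.

The simulation gives: the coupling partner has run out first, with 0 % of it left, conversion 88.2 %, side product 56.0 %.

At 0.0578 min this flask uses bis adduct 4.8 times as fast toward side product as toward triple product. At 50.0 min it holds 56.0 % side product against 2.02 % triple product. With 11.8 % starting material left, s puts the mono adduct at 29.5 %, and this flask holds 29.5 %. The neighbour charged with 0.900 equiv keeps 35.6 % starting material, so s puts its mono adduct at 39.6 %, and it holds 39.6 %.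

(All constants belong to no real substance; the run is a simulation.)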